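Achilleol A is disconnected at C5–C6 of its cyclohexane ring (C1 carbinol, C2 gem-dimethyl, C3 chain-bearing, C4 methylene-bearing). C5, C4 and the exocyclic CH2 form a 2-substituted allyl unit with equivalent termini, and C2 leaves C6 as the only enolizable carbon of a C1 ketone. The precursor is therefore a 2,5-dimethylene tetrahydropyran made from a δ-lactone: palladium ionizes its allylic C–O bond and the tethered enolate recloses at carbon, turning the oxygen heterocycle into the 4-methylenecyclohexanone in one operation. A reagent-controlled Ireland–Claisen rearrangement sets C3 beforehand; borohydride reduction sets C1 last.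

Key step: step 11

Remark: the sense of induction of the C2-symmetric bromoborane in step 8 is assigned by analogy with simple crotyl propanoates; if the (4S,5S)-reagent should give the antipode, its (4R,5R)-enantiomer is used with no other change.

Step 1
Reactants: 1 (2E,6E)-farnesyl bromide; 2 N-tert-butylethanimine
Product: 4 (4E,8E)-5,9,13-trimethyltetradeca-4,8,12-trienal, via alkylated imine 3 (not isolated)
Conditions: LiN(iPr)2, THF, −78 to 0 °C (on 2); then 1, −78 °C to rt; then aq. AcOH/NaOAc buffer, rt
Reagents that add atoms: water (SMILES O)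
Why: Stork-type metalloenamine alkylation, in which the lithio aza-enolate of 2 should displace the primary allylic bromide by SN2 without touching the E alkenes, after which mild hydrolysis of 3 releases the aldehyde.

Step 2
Reactants: 4 (4E,8E)-5,9,13-trimethyltetradeca-4,8,12-trienal
Product: 5 (6E,10E)-2,7,11,15-tetramethylhexadeca-1,6,10,14-tetraen-3-ol (racemic)
Conditions: CH2=C(CH3)MgBr, THF, −78 to 0 °C; aq. NH4Cl
Reagents that add atoms: isopropenylmagnesium bromide (SMILES C=C(C)[Mg]Br)
Why: Grignard 1,2-addition to the aldehyde should give the isopropenyl carbinol, whose stereocentre is racemic and is destroyed in step 3.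

Step 3
Reactants: 5 (6E,10E)-2,7,11,15-tetramethylhexadeca-1,6,10,14-tetraen-3-ol
Product: 7 ethyl (4E,8E,12E)-4,9,13,17-tetramethyloctadeca-4,8,12,16-tetraenoate, via mixed ketene acetal 6 (not isolated)
Conditions: CH3C(OEt)3 (excess), EtCO2H (cat.), 138 °C, EtOH distilled off
Reagents that add atoms: triethyl orthoacetate (SMILES CC(OCC)(OCC)OCC)
Why: Johnson–Claisen rearrangement through a chair transition state with the carbinol substituent equatorial (the axial alternative suffers a 1,3-diaxial clash with OEt) should give the E trisubstituted C4=C5 alkene.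

Step 4
Reactants: 7 ethyl (4E,8E,12E)-4,9,13,17-tetramethyloctadeca-4,8,12,16-tetraenoate
Product: 8 (4E,8E,12E)-4,9,13,17-tetramethyloctadeca-4,8,12,16-tetraenal
Conditions: iBu2AlH (1.05 equiv), toluene, −78 °C; aq. potassium sodium tartrate
Reagents that add atoms: none
Why: Low-temperature hydride reduction of the ester should stop at the aluminium hemiacetal, which gives the aldehyde on work-up while the isolated alkenes stay inert.

Step 5
Reactants: 8 (4E,8E,12E)-4,9,13,17-tetramethyloctadeca-4,8,12,16-tetraenal
Product: 9 dimethyl 2-[(4E,8E,12E)-4,9,13,17-tetramethyloctadeca-4,8,12,16-tetraen-1-ylidene]propanedioate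
Conditions: CH2(CO2Me)2, piperidine (cat.), AcOH (cat.), benzene, reflux, Dean–Stark
Reagents that add atoms: dimethyl malonate (SMILES COC(=O)CC(=O)OC)
Why: Knoevenagel condensation under amine/acid catalysis with azeotropic removal of water should give the alkylidene malonate, which has no alkene geometry to control.

Step 6
Reactants: 9 alkylidene malonate
Product: 10 2-[(4E,8E,12E)-4,9,13,17-tetramethyloctadeca-4,8,12,16-tetraen-1-ylidene]propane-1,3-diol
Conditions: iBu2AlH (4.5 equiv), CH2Cl2, −78 to 0 °C; aq. potassium sodium tartrate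
Reagents that add atoms: none
Why: The Lewis acidic aluminium hydride should reduce both esters by 1,2-addition rather than conjugate addition, giving the 2-alkylidene-1,3-diol.

Step 7
Reactants: 10 2-alkylidene-1,3-diol
Product: 11 (2E,6E,10E,14E)-2-(hydroxymethyl)-6,11,15,19-tetramethylicosa-2,6,10,14,18-pentaen-1-yl propanoate
Conditions: vinyl propanoate, Burkholderia cepacia lipase (Amano PS), tBuOMe, rt; the regioisomer and diester are separated and recycled by methanolysis
Reagents that add atoms: vinyl propanoate (SMILES CCC(=O)OC=C)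
Why: Lipase-catalysed irreversible transesterification should acylate the less hindered hydroxymethyl group (cis to the vinylic hydrogen, trans to the chain), giving the (2E)-monoester.

Step 8
Reactants: 11 (2E)-allylic monopropanoate
Product: 13 (4S)-3-methyl-5-methylidene-4-[(3E,7E,11E)-3,8,12,16-tetramethylheptadeca-3,7,11,15-tetraen-1-yl]oxan-2-one, via hydroxy acid 12 (not isolated)
Conditions: (4S,5S)-2-bromo-1,3-bis{[3,5-bis(trifluoromethyl)phenyl]sulfonyl}-4,5-diphenyl-1,3,2-diazaborolidine (2.2 equiv), Et3N (2.4 equiv), toluene/hexane, −78 to −20 °C, then rt; aqueous work-up; PPTS (cat.), CH2Cl2, rt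
Reagents that add atoms: none
Why: Enantioselective boron-mediated Ireland–Claisen rearrangement, in which one equivalent of the bromoborane masks the free hydroxyl as its B–O derivative, the second forms the boron ketene acetal, and the chair transition state with the chain equatorial, made diastereomeric by the C2-symmetric diazaborolidine, should set the chain-bearing stereocentre before the hydroxy acid 12 lactonizes (the methyl-bearing centre is erased in step 9).

Step 9
Reactants: 13 3-methyl δ-lactone
Product: 14 (4R)-3,3-dimethyl-5-methylidene-4-[(3E,7E,11E)-3,8,12,16-tetramethylheptadeca-3,7,11,15-tetraen-1-yl]oxan-2-one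
Conditions: LiN(iPr)2, THF, −78 °C; MeI, DMPU, −78 to −20 °C
Reagents that add atoms: iodomethane (SMILES CI)
Why: Lactone enolate alkylation should convert the α-methyl carbon into the gem-dimethyl carbon, while the adjacent chain-bearing carbon is not acidic and keeps its configuration (its descriptor changes only through priorities).

Step 10
Reactants: 14 gem-dimethyl δ-lactone
Product: 15 (4R)-3,3-dimethyl-2,5-dimethylidene-4-[(3E,7E,11E)-3,8,12,16-tetramethylheptadeca-3,7,11,15-tetraen-1-yl]oxane
Conditions: Cp2TiMe2 (2.5 equiv), toluene, 65 °C, dark; base-washed glassware, basic alumina filtration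
Reagents that add atoms: dimethyltitanocene (SMILES C[Ti](C)(C1C=CC=C1)C1C=CC=C1)
Why: Petasis methylenation by thermally generated Cp2Ti=CH2 should convert the lactone carbonyl into the exocyclic enol ether under non-acidic conditions that the polyene tolerates, and the quaternary neighbour prevents isomerization into the ring.

Step 11
Reactants: 15 2,5-dimethylidene tetrahydropyran
Product: 16 (3R)-2,2-dimethyl-4-methylidene-3-[(3E,7E,11E)-3,8,12,16-tetramethylheptadeca-3,7,11,15-tetraen-1-yl]cyclohexan-1-one
Conditions: Pd2(dba)3 (2.5 mol%), dppe (6 mol%), degassed DMSO, 60–80 °C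
Reagents that add atoms: none
Why: Proposed new method: zerovalent palladium is expected to ionize the allylic ring C–O bond of the cyclic allyl enol ether (the enol oxygen is a leaving group comparable to a phenoxide), giving a zwitterion in which a 2-substituted π-allyl cation and the ketone enolate stay tethered through the C3–C4 bond, and collapse at the enolate carbon gives the ketone irreversibly whereas collapse at oxygen only regenerates 15. The closest known reaction types are the palladium-catalysed 1,3 oxygen-to-carbon allyl shift of 2-alkylidene-5-vinyltetrahydrofurans to cyclopentanones, the palladium-induced ionization of γ-methylene-δ-valerolactones and the Tsuji–Trost allylation of ketone enolates; a thermal Claisen pathway is not available because the two exocyclic methylenes sit 1,4 across the ring. The six-membered carbocycle closes by C-attack of the enolate on a terminus of the π-allyl unit with the remaining C=C exocyclic, and both termini give the same product. No new stereocentre is formed and the chain-bearing carbon is not touched. The step needs C- over O-alkylation and a single enolate regiochemistry: O-alkylation is degenerate and reversible, the gem-dimethyl carbon blocks the other α-position, and the 2-substituted allyl has no β-hydrogen for elimination.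

Step 12
Reactants: 16 4-methylidene cyclohexanone
Product: 17 achilleol A
Conditions: NaBH4, MeOH, 0 °C
Reagents that add atoms: none
Why: Substrate-controlled hydride reduction, as for 4,4-dimethyl-3-oxo triterpenoids, should deliver hydride along the axial trajectory of the chain-equatorial conformer (and the equatorial trajectory of the chain-axial conformer, whose axial face is blocked), both giving the hydroxyl cis to the side chain, that is (1S).

Compound list
1 | (2E,6E)-farnesyl bromide, (2E,6E)-1-bromo-3,7,11-trimethyldodeca-2,6,10-triene | BrC/C=C(\C)CC/C=C(\C)CCC=C(C)C | starting material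
2 | N-tert-butylethanimine | CC=NC(C)(C)C | starting material
3 | N-tert-butyl-(4E,8E)-5,9,13-trimethyltetradeca-4,8,12-trien-1-imine | CC(C)(C)N=CCC/C=C(\C)CC/C=C(\C)CCC=C(C)C | intermediate
4 | (4E,8E)-5,9,13-trimethyltetradeca-4,8,12-trienal | O=CCC/C=C(\C)CC/C=C(\C)CCC=C(C)C | intermediate
5 | (6E,10E)-2,7,11,15-tetramethylhexadeca-1,6,10,14-tetraen-3-ol (racemic) | C=C(C)C(O)CC/C=C(\C)CC/C=C(\C)CCC=C(C)C | intermediate
6 | (6E,10E)-3-[(1-ethoxyethenyl)oxy]-2,7,11,15-tetramethylhexadeca-1,6,10,14-tetraene | C=C(OCC)OC(C(C)=C)CC/C=C(\C)CC/C=C(\C)CCC=C(C)C | intermediate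
7 | ethyl (4E,8E,12E)-4,9,13,17-tetramethyloctadeca-4,8,12,16-tetraenoate | CCOC(=O)CC/C(C)=C/CC/C=C(\C)CC/C=C(\C)CCC=C(C)C | intermediate
8 | (4E,8E,12E)-4,9,13,17-tetramethyloctadeca-4,8,12,16-tetraenal | O=CCC/C(C)=C/CC/C=C(\C)CC/C=C(\C)CCC=C(C)C | intermediate
9 | dimethyl 2-[(4E,8E,12E)-4,9,13,17-tetramethyloctadeca-4,8,12,16-tetraen-1-ylidene]propanedioate | COC(=O)C(=CCC/C(C)=C/CC/C=C(\C)CC/C=C(\C)CCC=C(C)C)C(=O)OC | intermediate
10 | 2-[(4E,8E,12E)-4,9,13,17-tetramethyloctadeca-4,8,12,16-tetraen-1-ylidene]propane-1,3-diol | OCC(CO)=CCC/C(C)=C/CC/C=C(\C)CC/C=C(\C)CCC=C(C)C | intermediate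
11 | (2E,6E,10E,14E)-2-(hydroxymethyl)-6,11,15,19-tetramethylicosa-2,6,10,14,18-pentaen-1-yl propanoate | CCC(=O)OC/C(CO)=C/CC/C(C)=C/CC/C=C(\C)CC/C=C(\C)CCC=C(C)C | intermediate
12 | (3S,6E,10E,14E)-3-(3-hydroxyprop-1-en-2-yl)-2,6,11,15,19-pentamethylicosa-6,10,14,18-tetraenoic acid (configuration at C2 immaterial) | OC(=O)C(C)[C@@H](C(=C)CO)CC/C(C)=C/CC/C=C(\C)CC/C=C(\C)CCC=C(C)C | intermediate
13 | (4S)-3-methyl-5-methylidene-4-[(3E,7E,11E)-3,8,12,16-tetramethylheptadeca-3,7,11,15-tetraen-1-yl]oxan-2-one (configuration at C3 immaterial) | CC1C(=O)OCC(=C)[C@H]1CC/C(C)=C/CC/C=C(\C)CC/C=C(\C)CCC=C(C)C | intermediate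
14 | (4R)-3,3-dimethyl-5-methylidene-4-[(3E,7E,11E)-3,8,12,16-tetramethylheptadeca-3,7,11,15-tetraen-1-yl]oxan-2-one | CC1(C)C(=O)OCC(=C)[C@H]1CC/C(C)=C/CC/C=C(\C)CC/C=C(\C)CCC=C(C)C | intermediate
15 | (4R)-3,3-dimethyl-2,5-dimethylidene-4-[(3E,7E,11E)-3,8,12,16-tetramethylheptadeca-3,7,11,15-tetraen-1-yl]oxane | CC1(C)C(=C)OCC(=C)[C@H]1CC/C(C)=C/CC/C=C(\C)CC/C=C(\C)CCC=C(C)C | intermediate
16 | (3R)-2,2-dimethyl-4-methylidene-3-[(3E,7E,11E)-3,8,12,16-tetramethylheptadeca-3,7,11,15-tetraen-1-yl]cyclohexan-1-one | C=C1CCC(=O)C(C)(C)[C@@H]1CC/C(C)=C/CC/C=C(\C)CC/C=C(\C)CCC=C(C)C | intermediate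
17 | achilleol A, (1S,3R)-2,2-dimethyl-4-methylidene-3-[(3E,7E,11E)-3,8,12,16-tetramethylheptadeca-3,7,11,15-tetraen-1-yl]cyclohexan-1-ol | C=C1CC[C@H](O)C(C)(C)[C@@H]1CC/C(C)=C/CC/C=C(\C)CC/C=C(\C)CCC=C(C)C | target

Total step count: 12. Longest linear sequence: 12 steps (the route is linear from 1 and 2).

The three steps most likely to fail:

First, step 11, the proposed new method. The unactivated allyl enol ether may resist oxidative addition, or traces of acid may hydrolyse it before ionization. The fallback uses known chemistry, sets out from 15 and returns at 16. Mild hydrolysis (PPTS, THF/H2O, rt) should give the hydroxy methyl ketone F1, in equilibrium with its lactol. Methyl chloroformate and pyridine should convert it into the allylic methyl carbonate F2. LiN(SiMe3)2 (THF, −78 °C) followed by Pd(PPh3)4 should then effect the classical intramolecular Tsuji–Trost allylation of the lithium enolate, closing the same C5–C6 bond to give 16.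

Second, step 8. Boron enolization may be incomplete or geometrically impure next to the masked hydroxyl, which would erode the enantiomeric purity at the chain-bearing carbon. The fallback replaces the sigmatropic route by a catalytic conjugate addition, sets out from 9 and returns at 14. A copper bis(oxazoline)-catalysed Mukaiyama–Michael addition ([Cu(tBu-box)](SbF6)2, (CF3)2CHOH, toluene/CH2Cl2, −78 °C; ligand enantiomer chosen for the 3R product) of 1-methoxy-2-methyl-1-(trimethylsilyloxy)prop-1-ene to 9 should give the triester F3. Saponification of one malonate ester (KOH, 1 equiv, MeOH/THF, 0 °C) should give the malonic half acid F4. Mannich-type decarboxylative methylenation (paraformaldehyde, Et2NH, THF, reflux) should give the acrylate diester F5. iBu2AlH (CH2Cl2, −78 °C) should reduce only the acrylate ester, and the resulting hydroxy ester should lactonize (PPTS) to 14.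

Third, step 12. Facial selectivity of hydride delivery to the conformationally mobile ring may be poor. The fallback sets out from 16 and returns at 17. It replaces substrate control by reagent control: a Corey–Bakshi–Shibata reduction ((R)-2-methyl-CBS-oxazaborolidine (cat.), BH3·SMe2, THF, −20 °C), with the quaternary carbon as the large and the ring CH2 as the small substituent, should give the (1S) alcohol. It makes no new compound (F0).

Further compounds
F1 | step 11 | (4R,7E,11E,15E)-4-(3-hydroxyprop-1-en-2-yl)-3,3,7,12,16,20-hexamethylhenicosa-7,11,15,19-tetraen-2-one | CC(=O)C(C)(C)[C@@H](C(=C)CO)CC/C(C)=C/CC/C=C(\C)CC/C=C(\C)CCC=C(C)C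
F2 | step 11 | methyl 2-[(4R,7E,11E,15E)-3,3,7,12,16,20-hexamethyl-2-oxohenicosa-7,11,15,19-tetraen-4-yl]prop-2-en-1-yl carbonate | CC(=O)C(C)(C)[C@@H](C(=C)COC(=O)OC)CC/C(C)=C/CC/C=C(\C)CC/C=C(\C)CCC=C(C)C
F3 | step 8 | dimethyl 2-[(3R,6E,10E,14E)-1-methoxy-2,2,6,11,15,19-hexamethyl-1-oxoicosa-6,10,14,18-tetraen-3-yl]propanedioate | COC(=O)C(C)(C)[C@@H](C(C(=O)OC)C(=O)OC)CC/C(C)=C/CC/C=C(\C)CC/C=C(\C)CCC=C(C)C
F4 | step 8 | 3-methoxy-2-[(3R,6E,10E,14E)-1-methoxy-2,2,6,11,15,19-hexamethyl-1-oxoicosa-6,10,14,18-tetraen-3-yl]-3-oxopropanoic acid | COC(=O)C(C)(C)[C@@H](C(C(=O)O)C(=O)OC)CC/C(C)=C/CC/C=C(\C)CC/C=C(\C)CCC=C(C)C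
F5 | step 8 | methyl (3S,6E,10E,14E)-3-(3-methoxy-3-oxoprop-1-en-2-yl)-2,2,6,11,15,19-hexamethylicosa-6,10,14,18-tetraenoate | COC(=O)C(C)(C)[C@@H](C(=C)C(=O)OC)CC/C(C)=C/CC/C=C(\C)CC/C=C(\C)CCC=C(C)C
F0 | step 12 | none | none
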